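The route disconnects the C1–C14 bond of the fourteen-membered carbocycle. C1 is the allylic carbon of a 2-propenoate (a Morita–Baylis–Hillman unit) and C14 is the α-carbon of the C13 ketone, so both can be stored in one sixteen-membered β-keto lactone, C1–O–C(=O)–C14. A chiral tertiary amine opens that lactone at the acrylate CH2, CO2 is lost and the C13/C14 enolate closes back onto C1: the carbocycle, the C1–C14 bond and the C1 stereocentre arise in one operation. The precursor is the keto-lactone carrying the linalool-derived C4/C5/C8/C9 oxygen array, the C4 hydroxyl as a triethylsilyl ether.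

Key step: step 17

Remark: atoms are numbered C1–C14 around the carbocycle (C1 propenoate-bearing, C4 carbinol, C5/C8 ether carbons, C9 acetate, C11=C12, C13 carbinol; target 1S,4S,5R,8S,9R,13S,11E). The C4 hydroxyl is assumed to need a silyl ether from step 3 to step 19, because free it lies 1,4 to C1 and could form a lactol with the C1 aldehyde, trap the acylketene, or close a tetrahydrofuran onto the allylammonium ion.

Step 1
Reactants: 1 (S)-linalool
Product: 2 (2E,6S)-2,6-dimethylocta-2,7-diene-1,6-diol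
Conditions: SeO2 (0.3 equiv), t-BuOOH (70% aq), salicylic acid (cat.), CH2Cl2, 0 °C → rt
Reagents that add atoms: tert-butyl hydroperoxide, CC(C)(C)OO
Why: Riley allylic oxidation (ene reaction, then [2,3]-sigmatropic shift, SeO2 turned over by the hydroperoxide) should hydroxylate the (E)-methyl group of the trisubstituted alkene, while the vinyl group and the tertiary carbinol stereocentre are not touched.

Step 2
Reactants: 2 (2E,6S)-2,6-dimethylocta-2,7-diene-1,6-diol
Product: 4 (2S)-2-[(2R,5S)-5-ethenyl-5-methyloxolan-2-yl]propane-1,2-diol, via epoxy alcohol 3 (not isolated)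
Conditions: Ti(OiPr)4 (10 mol %), L-(+)-diisopropyl tartrate (12 mol %), t-BuOOH (decane), 4 Å MS, CH2Cl2, −20 °C; then PPTS (cat.), 0 °C → rt
Reagents that add atoms: tert-butyl hydroperoxide, CC(C)(C)OO
Why: Katsuki–Sharpless asymmetric epoxidation of the (E)-2-methylallylic alcohol with L-(+)-tartrate should give the (2S,3S)-epoxy alcohol 3 under reagent control (the tertiary vinyl carbinol is a poor substrate), and 5-exo opening at the secondary epoxide carbon by the tertiary hydroxyl with inversion sets C5 (R) while the retained epoxide oxygen becomes the C4 (S) carbinol.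

Step 3
Reactants: 4 (2S)-2-[(2R,5S)-5-ethenyl-5-methyloxolan-2-yl]propane-1,2-diol
Product: 5 (2R,5S)-2-[(2S)-1,2-bis(triethylsilyloxy)propan-2-yl]-5-ethenyl-5-methyloxolane
Conditions: TESOTf (2.6 equiv), 2,6-lutidine, CH2Cl2, −78 → 0 °C
Reagents that add atoms: triethylsilyl trifluoromethanesulfonate, CC[Si](CC)(CC)OS(=O)(=O)C(F)(F)F
Why: silyl triflate with a hindered pyridine base silylates tertiary as well as primary hydroxyls, giving a primary silyl ether that can later be oxidised directly and a tertiary one that lasts to the end.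

Step 4
Reactants: 5 (2R,5S)-2-[(2S)-1,2-bis(triethylsilyloxy)propan-2-yl]-5-ethenyl-5-methyloxolane
Product: 7 (2S,5R)-5-[(2S)-1,2-bis(triethylsilyloxy)propan-2-yl]-2-methyloxolane-2-carbaldehyde, via ozonide 6 (not isolated)
Conditions: O3, CH2Cl2, −78 °C; then PPh3, −78 °C → rt
Reagents that add atoms: ozone, [O-][O+]=O
Why: ozonolysis with reductive work-up cleaves the only alkene to the C9 aldehyde, which cannot epimerise because C8 is quaternary, and silyl ethers are inert to ozone.

Step 5
Reactants: 7 (2S,5R)-5-[(2S)-1,2-bis(triethylsilyloxy)propan-2-yl]-2-methyloxolane-2-carbaldehyde; 8 allylmagnesium bromide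
Product: 10 (1R)-1-{(2S,5R)-5-[(2S)-1,2-bis(triethylsilyloxy)propan-2-yl]-2-methyloxolan-2-yl}but-3-en-1-ol, via borinate 9 (not isolated)
Conditions: (+)-Ipc2BOMe [(+)-B-methoxydiisopinocampheylborane, from (−)-α-pinene], allylMgBr, Et2O, −78 °C → rt; then 7, −78 °C; then HOCH2CH2NH2, rt
Reagents that add atoms: allylmagnesium bromide, C=CC[Mg]Br
Why: Brown allylboration through a chair six-membered transition state, in which the (−)-α-pinene-derived reagent should deliver allyl to the Re face of the aldehyde and set C9 (R) under reagent control, the same sense as the Felkin–Anh preference of this α-alkoxy aldehyde (ring oxygen anti, methyl as the small group).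

Step 6
Reactants: 10 (1R)-1-{(2S,5R)-5-[(2S)-1,2-bis(triethylsilyloxy)propan-2-yl]-2-methyloxolan-2-yl}but-3-en-1-ol
Product: 11 (1R)-1-{(2S,5R)-5-[(2S)-1,2-bis(triethylsilyloxy)propan-2-yl]-2-methyloxolan-2-yl}but-3-en-1-yl acetate
Conditions: Ac2O, DMAP (cat.), pyridine, CH2Cl2, rt
Reagents that add atoms: acetic anhydride, CC(=O)OC(C)=O
Why: DMAP-catalysed acylation of the only free hydroxyl installs the C9 acetate of the target with retention.

Step 7
Reactants: 11 (1R)-1-{(2S,5R)-5-[(2S)-1,2-bis(triethylsilyloxy)propan-2-yl]-2-methyloxolan-2-yl}but-3-en-1-yl acetate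
Product: 12 (1R)-1-{(2S,5R)-2-methyl-5-[(2R)-1-oxo-2-(triethylsilyloxy)propan-2-yl]oxolan-2-yl}but-3-en-1-yl acetate (C3 aldehyde; the C4 descriptor changes only because CHO now outranks C5)
Conditions: (COCl)2, DMSO, CH2Cl2, −78 → −30 °C; then Et3N, −78 °C → rt
Reagents that add atoms: none
Why: under Swern conditions a primary triethylsilyl ether is converted directly into the aldehyde (silyl transfer to chloride, then the usual alkoxysulfonium ylide collapse), whereas the tertiary silyl ether has no carbinol hydrogen and is too hindered to react, and the acetate and alkene are inert.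

Step 8
Reactants: 12 C3 aldehyde; 13 (triphenylphosphoranylidene)acetaldehyde
Product: 14 (1R)-1-{(2S,5R)-2-methyl-5-[(2S,3E)-5-oxo-2-(triethylsilyloxy)pent-3-en-2-yl]oxolan-2-yl}but-3-en-1-yl acetate
Conditions: Ph3P=CHCHO (1.5 equiv), toluene, 80 °C
Reagents that add atoms: (triphenylphosphoranylidene)acetaldehyde, O=CC=P(c1ccccc1)(c1ccccc1)c1ccccc1
Why: Wittig reaction of a stabilised formyl ylide adds C2 and C1 as an (E)-enal; the non-enolisable α-alkoxy aldehyde is more electrophilic than the conjugated product, which limits double homologation.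

Step 9
Reactants: 14 (E)-enal
Product: 15 (1R)-1-{(2S,5R)-2-methyl-5-[(2S)-5-oxo-2-(triethylsilyloxy)pentan-2-yl]oxolan-2-yl}but-3-en-1-yl acetate (C1 aldehyde)
Conditions: Hantzsch ester (1.2 equiv), dibenzylammonium trifluoroacetate (10 mol %), THF, rt
Reagents that add atoms: none
Why: iminium-catalysed transfer hydrogenation reduces only the enal C=C, leaving the aldehyde, the terminal alkene, the acetate and the silyl ether untouched.

Step 10
Reactants: 15 C1 aldehyde; 16 methyl acrylate
Product: 17 Morita–Baylis–Hillman alcohol: methyl 2-methylidene-3-hydroxy ester at C1 with C4–OSiEt3, C9–OAc and a C10 allyl terminus (C11H=CH2); (4S,5R,8S,9R), both C1 epimers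
Conditions: methyl acrylate (10 equiv, neat), 3-hydroxyquinuclidine (0.5 equiv), rt
Reagents that add atoms: methyl acrylate, C=CC(=O)OC
Why: Morita–Baylis–Hillman reaction of an unbranched aliphatic aldehyde under protic-amine catalysis without added alcohol, so the acetate is safe; C1 forms as both epimers, which is acceptable because C1 becomes planar in step 17.

Step 11
Reactants: 17 Morita–Baylis–Hillman alcohol
Product: 18 C1 triethylsilyl ether of 17 (C1 and C4 O-triethylsilyl, C9–OAc); (4S,5R,8S,9R), both C1 epimers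
Conditions: TESCl, imidazole, DMF, 0 °C → rt
Reagents that add atoms: chlorotriethylsilane, CC[Si](Cl)(CC)CC
Why: silylation of the only free hydroxyl gives an ether-type protecting group, which unlike an ester cannot act as an SN2′ leaving group when DMAP is used in step 14.

Step 12
Reactants: 18 C1 silyl ether; 19 methacrolein
Product: 20 (11E)-C13 enal: 18 in which C11H=CH2 has become C11H=C12(CH3)–C13HO
Conditions: methacrolein (10 equiv), second-generation Grubbs catalyst RuCl2(=CHPh)(PCy3)(H2IMes) (5 mol %), CH2Cl2, 40 °C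
Reagents that add atoms: methacrolein, C=C(C)C=O
Why: olefin cross-metathesis of a terminal alkene with methacrolein should give the (E)-2-methyl enal under thermodynamic control, while the hindered 2-substituted acrylate of the Morita–Baylis–Hillman unit does not engage.

Step 13
Reactants: 20 C13 enal
Product: 21 (11E)-C13 carboxylic acid
Conditions: NaClO2, NaH2PO4, 2-methyl-2-butene, t-BuOH/H2O, 0 °C → rt
Reagents that add atoms: sodium chlorite, [Na+].[O-]Cl=O
Why: Pinnick oxidation converts the enal to the acid without touching alkenes (hypochlorite scavenged), esters or the silyl ethers at this buffered pH.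

Step 14
Reactants: 21 C13 acid; 22 Meldrum's acid
Product: 23 C13 acyl Meldrum's acid (enol form), C1 and C4 O-triethylsilyl
Conditions: Meldrum's acid, DCC, DMAP, CH2Cl2, 0 °C → rt; aq KHSO4 wash
Reagents that add atoms: Meldrum's acid, CC1(C)OC(=O)CC(=O)O1
Why: carbodiimide/DMAP C-acylation of Meldrum's acid by the unsaturated acid adds C14 and the future lactone carbonyl as a masked acylketene, with C1–OH silylated so that no ester can form.

Step 15
Reactants: 23 acyl Meldrum's acid
Product: 24 C1-hydroxy acyl Meldrum's acid (C4–OSiEt3 retained)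
Conditions: HF·pyridine, pyridine, THF, 0 °C
Reagents that add atoms: none
Why: buffered HF·pyridine should cleave the secondary C1 silyl ether much faster than the tertiary, neopentyl-like C4 silyl ether, and the acidic acyl Meldrum's acid, the acetate and the esters tolerate the reagent.

Step 16
Reactants: 24 C1-hydroxy acyl Meldrum's acid
Product: 26 sixteen-membered β-keto lactone (C1–O–C(=O)–C14; C4–OSiEt3; 4S,5R,8S,9R,11E; both C1 epimers), via acylketene 25 (not isolated)
Conditions: toluene, 100 °C, 0.5 mM (syringe-pump addition)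
Reagents that add atoms: none
Why: thermal fragmentation of the acyl Meldrum's acid releases acetone and CO2, and the resulting acylketene is trapped by the C1 hydroxyl, the only free OH, in an acylketene macrolactonisation under high dilution.

Step 17
Reactants: 26 sixteen-membered β-keto lactone
Product: 29 fourteen-membered C13 enone (1S,4S,5R,8S,9R,11E; C4–OSiEt3), via ammonium carboxylate zwitterion 27 (not isolated), via ammonium enolate zwitterion 28 (not isolated)
Conditions: (DHQD)2PHAL or (DHQ)2PHAL [hydroquinidine or hydroquinine 1,4-phthalazinediyl diether] (20 mol %; the pseudoenantiomer that gives (1S)-29), 4 Å MS, THF, 40 °C, 1 mM (slow addition of 26)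
Reagents that add atoms: none
Why: Proposed new method: a quinuclidine nitrogen of the catalyst adds to the acrylate CH2 of 26 (SN2′) and the C1–O bond breaks to give allylammonium β-keto carboxylate 27, loss of CO2 unmasks the regiodefined C13/C14 enolate 28, and C14 attacks C1 in a second SN2′ step that expels the amine and restores the exo-methylene. The closest known reactions are cinchona-amine-catalysed allylic alkylations of Morita–Baylis–Hillman carbonates by β-keto esters and decarboxylative allylations of allyl β-keto esters; here the two are merged and the nucleophile is a non-stabilised ketone enolate. The fourteen-membered ring closes by an exo-trig SN2′ C-alkylation inside the zwitterion, so the sixteen-membered lactone contracts by excision of its O–C(=O) unit as CO2. C1 is the new stereocentre: both C1 epimers of 26 converge on one planar allyl unit and the face is chosen by the chiral ammonium leaving group, so whichever pseudoenantiomer delivers 1S with this tether is taken. Attack at C1 and not at CH2 follows from the addition–elimination sequence, since the amine occupies CH2; a catalyst without OH, molecular sieves and slow addition at 1 mM keep the enolate from being protonated by unreacted β-keto ester or alkylated intermolecularly, and the C4 silyl ether removes the one internal oxygen nucleophile that could close a tetrahydrofuran onto C1.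

Step 18
Reactants: 29 fourteen-membered C13 enone
Product: 31 C4-O-triethylsilyl ether of the target (1S,4S,5R,8S,9R,13S,11E), via catecholborate ester 30 (not isolated)
Conditions: (R)-2-methyl-CBS-oxazaborolidine [(R)-1-methyl-3,3-diphenyltetrahydro-1H,3H-pyrrolo[1,2-c][1,3,2]oxazaborole] (0.5 equiv), catecholborane, toluene, −78 °C; then MeOH, pH 7 buffer
Reagents that add atoms: none
Why: Corey–Bakshi–Shibata reduction in which the α-methyl alkenyl group (C12) acts as the large and C14H2 as the small substituent, so the (R)-catalyst should deliver hydride to give 13S under reagent control, with catecholborane at low temperature sparing the alkenes and esters.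

Step 19
Reactants: 31 C4-O-triethylsilyl ether of the target
Product: 32 target, CNP0266699.4 (1S,4S,5R,8S,9R,13S,11E)
Conditions: HF·pyridine, pyridine, THF, 0 °C → rt
Reagents that add atoms: none
Why: fluoride-mediated cleavage of the tertiary silyl ether under buffered conditions frees the C4 carbinol without acyl migration, allylic ionisation at C13 or addition to the acrylate.

Compound list
1 | (S)-linalool, (3S)-3,7-dimethylocta-1,6-dien-3-ol | CC(C)=CCC[C@](C)(O)C=C | starting material
2 | (2E,6S)-2,6-dimethylocta-2,7-diene-1,6-diol | OC/C(C)=C/CC[C@](C)(O)C=C | intermediate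
3 | [(2S,3S)-3-[(3S)-3-hydroxy-3-methylpent-4-en-1-yl]-2-methyloxiran-2-yl]methanol | OC[C@]1(C)O[C@H]1CC[C@](C)(O)C=C | intermediate (not isolated)
4 | (2S)-2-[(2R,5S)-5-ethenyl-5-methyloxolan-2-yl]propane-1,2-diol | OC[C@](C)(O)[C@H]1CC[C@](C)(O1)C=C | intermediate
5 | (2R,5S)-2-[(2S)-1,2-bis(triethylsilyloxy)propan-2-yl]-5-ethenyl-5-methyloxolane | CC[Si](CC)(CC)OC[C@](C)(O[Si](CC)(CC)CC)[C@H]1CC[C@](C)(O1)C=C | intermediate
6 | 1,2,4-trioxolane (ozonide) of 5, mixture at the trioxolane carbon | CC[Si](CC)(CC)OC[C@](C)(O[Si](CC)(CC)CC)[C@H]1CC[C@](C)(O1)C1OCOO1 | intermediate (not isolated)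
7 | (2S,5R)-5-[(2S)-1,2-bis(triethylsilyloxy)propan-2-yl]-2-methyloxolane-2-carbaldehyde | CC[Si](CC)(CC)OC[C@](C)(O[Si](CC)(CC)CC)[C@H]1CC[C@](C)(O1)C=O | intermediate
8 | allylmagnesium bromide | C=CC[Mg]Br | starting material
9 | diisopinocampheylborinate of 10 (9R) | CC[Si](CC)(CC)OC[C@](C)(O[Si](CC)(CC)CC)[C@H]1CC[C@](C)(O1)[C@H](OB([C@H]1C[C@H]2C[C@@H]([C@@H]1C)C2(C)C)[C@H]1C[C@H]2C[C@@H]([C@@H]1C)C2(C)C)CC=C | intermediate (not isolated)
10 | (1R)-1-{(2S,5R)-5-[(2S)-1,2-bis(triethylsilyloxy)propan-2-yl]-2-methyloxolan-2-yl}but-3-en-1-ol | CC[Si](CC)(CC)OC[C@](C)(O[Si](CC)(CC)CC)[C@H]1CC[C@](C)(O1)[C@H](O)CC=C | intermediate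
11 | (1R)-1-{(2S,5R)-5-[(2S)-1,2-bis(triethylsilyloxy)propan-2-yl]-2-methyloxolan-2-yl}but-3-en-1-yl acetate | CC[Si](CC)(CC)OC[C@](C)(O[Si](CC)(CC)CC)[C@H]1CC[C@](C)(O1)[C@H](OC(C)=O)CC=C | intermediate
12 | (1R)-1-{(2S,5R)-2-methyl-5-[(2R)-1-oxo-2-(triethylsilyloxy)propan-2-yl]oxolan-2-yl}but-3-en-1-yl acetate | O=C[C@](C)(O[Si](CC)(CC)CC)[C@H]1CC[C@](C)(O1)[C@H](OC(C)=O)CC=C | intermediate
13 | (triphenylphosphoranylidene)acetaldehyde | O=CC=P(c1ccccc1)(c1ccccc1)c1ccccc1 | starting material
14 | (1R)-1-{(2S,5R)-2-methyl-5-[(2S,3E)-5-oxo-2-(triethylsilyloxy)pent-3-en-2-yl]oxolan-2-yl}but-3-en-1-yl acetate | O=C/C=C/[C@](C)(O[Si](CC)(CC)CC)[C@H]1CC[C@](C)(O1)[C@H](OC(C)=O)CC=C | intermediate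
15 | (1R)-1-{(2S,5R)-2-methyl-5-[(2S)-5-oxo-2-(triethylsilyloxy)pentan-2-yl]oxolan-2-yl}but-3-en-1-yl acetate | O=CCC[C@](C)(O[Si](CC)(CC)CC)[C@H]1CC[C@](C)(O1)[C@H](OC(C)=O)CC=C | intermediate
16 | methyl acrylate | C=CC(=O)OC | starting material
17 | Morita–Baylis–Hillman alcohol (C1–OH, C4–OSiEt3, C9–OAc, C11H=CH2; 4S,5R,8S,9R; C1 epimers) | C=C(C(=O)OC)C(O)CC[C@](C)(O[Si](CC)(CC)CC)[C@H]1CC[C@](C)(O1)[C@H](OC(C)=O)CC=C | intermediate
18 | C1-O-triethylsilyl ether of 17 | C=C(C(=O)OC)C(O[Si](CC)(CC)CC)CC[C@](C)(O[Si](CC)(CC)CC)[C@H]1CC[C@](C)(O1)[C@H](OC(C)=O)CC=C | intermediate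
19 | methacrolein | C=C(C)C=O | starting material
20 | (11E)-C13 enal (C1, C4 O-triethylsilyl; C9–OAc) | C=C(C(=O)OC)C(O[Si](CC)(CC)CC)CC[C@](C)(O[Si](CC)(CC)CC)[C@H]1CC[C@](C)(O1)[C@H](OC(C)=O)C/C=C(\C)C=O | intermediate
21 | (11E)-C13 carboxylic acid | C=C(C(=O)OC)C(O[Si](CC)(CC)CC)CC[C@](C)(O[Si](CC)(CC)CC)[C@H]1CC[C@](C)(O1)[C@H](OC(C)=O)C/C=C(\C)C(=O)O | intermediate
22 | Meldrum's acid, 2,2-dimethyl-1,3-dioxane-4,6-dione | CC1(C)OC(=O)CC(=O)O1 | starting material
23 | C13 acyl Meldrum's acid, enol form (C1, C4 O-triethylsilyl) | C=C(C(=O)OC)C(O[Si](CC)(CC)CC)CC[C@](C)(O[Si](CC)(CC)CC)[C@H]1CC[C@](C)(O1)[C@H](OC(C)=O)C/C=C(\C)C(O)=C1C(=O)OC(C)(C)OC1=O | intermediate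
24 | C1-hydroxy acyl Meldrum's acid (C4–OSiEt3) | C=C(C(=O)OC)C(O)CC[C@](C)(O[Si](CC)(CC)CC)[C@H]1CC[C@](C)(O1)[C@H](OC(C)=O)C/C=C(\C)C(O)=C1C(=O)OC(C)(C)OC1=O | intermediate
25 | C13 acylketene with free C1–OH | C=C(C(=O)OC)C(O)CC[C@](C)(O[Si](CC)(CC)CC)[C@H]1CC[C@](C)(O1)[C@H](OC(C)=O)C/C=C(\C)C(=O)C=C=O | intermediate (not isolated)
26 | sixteen-membered β-keto lactone, C4-O-triethylsilyl (4S,5R,8S,9R,11E; C1 epimers) | C=C(C(=O)OC)C1CC[C@](C)(O[Si](CC)(CC)CC)[C@H]2CC[C@](C)(O2)[C@H](OC(C)=O)C/C=C(\C)C(=O)CC(=O)O1 | intermediate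
27 | allylammonium β-keto carboxylate zwitterion (catalyst nitrogen on the acrylate CH2, C1=Cα alkene; structures 27 and 28 do not show the hand of the catalyst) | CCC1C[N+]2(CC(C(=O)OC)=CCC[C@](C)(O[Si](CC)(CC)CC)[C@H]3CC[C@](C)(O3)[C@H](OC(C)=O)C/C=C(\C)C(=O)CC(=O)[O-])CCC1CC2C(Oc1nnc(OC(c2ccnc3ccc(OC)cc23)C2CC3CCN2CC3CC)c2ccccc12)c1ccnc2ccc(OC)cc12 | intermediate (not isolated)
28 | allylammonium C13/C14 enolate zwitterion | CCC1C[N+]2(CC(C(=O)OC)=CCC[C@](C)(O[Si](CC)(CC)CC)[C@H]3CC[C@](C)(O3)[C@H](OC(C)=O)C/C=C(\C)C([O-])=C)CCC1CC2C(Oc1nnc(OC(c2ccnc3ccc(OC)cc23)C2CC3CCN2CC3CC)c2ccccc12)c1ccnc2ccc(OC)cc12 | intermediate (not isolated)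
29 | fourteen-membered C13 enone, C4-O-triethylsilyl (1S,4S,5R,8S,9R,11E) | C=C(C(=O)OC)[C@H]1CC[C@](C)(O[Si](CC)(CC)CC)[C@H]2CC[C@](C)(O2)[C@H](OC(C)=O)C/C=C(\C)C(=O)C1 | intermediate
30 | C13 catecholborate ester of 31 | C=C(C(=O)OC)[C@H]1CC[C@](C)(O[Si](CC)(CC)CC)[C@H]2CC[C@](C)(O2)[C@H](OC(C)=O)C/C=C(\C)[C@@H](OB2Oc3ccccc3O2)C1 | intermediate (not isolated)
31 | C4-O-triethylsilyl ether of the target (1S,4S,5R,8S,9R,13S,11E) | C=C(C(=O)OC)[C@H]1CC[C@](C)(O[Si](CC)(CC)CC)[C@H]2CC[C@](C)(O2)[C@H](OC(C)=O)C/C=C(\C)[C@@H](O)C1 | intermediate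
32 | CNP0266699.4 (1S,4S,5R,8S,9R,13S,11E) | C=C(C(=O)OC)[C@H]1CC[C@](C)(O)[C@H]2CC[C@](C)(O2)[C@H](OC(C)=O)C/C=C(\C)[C@@H](O)C1 | target

Total step count: 19. Longest linear sequence: 19 steps (1 → 32).

Steps most likely to fail

Step 17 (proposed new method). The decarboxylated enolate may be protonated by unreacted β-keto ester before it cyclises, the open zwitterion may alkylate intermolecularly, or the C1 face may be poorly controlled. The fallback makes the C1–C14 bond intermolecularly with a stabilised nucleophile and closes the ring at C11=C12 by known chemistry; it sets out from 17 and returns at 29. Alcohol 17 is converted with Boc2O/DMAP into the tert-butyl carbonate F1. The nucleophile is prepared from 2-(diethoxyphosphoryl)propanoic acid and 22 (DCC, DMAP), giving the acyl Meldrum's acid F2, which on heating with allyl alcohol in toluene gives allyl 4-(diethoxyphosphoryl)-3-oxopentanoate F3. Cinchona-amine-catalysed allylic alkylation of F1 with F3 ((DHQD)2PHAL or (DHQ)2PHAL, whichever delivers the drawn C1 epimer; toluene, rt; SN2′/SN2′, catalyst-controlled 1S) gives the C1-alkylated keto ester F4. Pd(OAc)2/PPh3 with HCO2H/Et3N removes the allyl ester with decarboxylation to give the β-ketophosphonate F5. Lemieux–Johnson cleavage (OsO4 cat., NaIO4, 2,6-lutidine, dioxane/H2O) of the terminal alkene gives the C11 aldehyde F6. An intramolecular Horner–Wadsworth–Emmons reaction (LiCl, iPr2NEt, MeCN, 1 mM) then closes the fourteen-membered (E)-enone 29.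

Step 18. Hydride delivery in the flexible macrocycle may follow the substrate's bias and not the catalyst's, giving poor facial selectivity at C13. The fallback uses substrate control followed by inversion; it sets out from 29 and returns at 31. Luche reduction (NaBH4, CeCl3·7H2O, MeOH, −78 °C) gives the allylic alcohol. If the 13R alcohol F7 predominates, Mitsunobu inversion with chloroacetic acid (PPh3, DIAD, toluene, 0 °C) gives the 13S chloroacetate F8, and thiourea/NaHCO3 in EtOH removes the chloroacetyl group selectively in the presence of the C9 acetate to give 31.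

Step 10. The amine-catalysed addition to an enolisable aliphatic aldehyde may stall, with aldol self-condensation of 15 taking over. The fallback replaces the reversible catalytic pathway by a stoichiometric nucleophile; it sets out from 15 and returns at 17. [α-(Methoxycarbonyl)vinyl]diisobutylaluminium, generated from methyl propiolate and i-Bu2AlH with HMPA in THF at 0 °C, is added to 15 and gives 17 directly by 1,2-addition.

Further compounds
F1 | step 17 | tert-butyl carbonate of 17 (C1–OBoc; C1 epimers) | C=C(C(=O)OC)C(OC(=O)OC(C)(C)C)CC[C@](C)(O[Si](CC)(CC)CC)[C@H]1CC[C@](C)(O1)[C@H](OC(C)=O)CC=C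
F2 | step 17 | 5-[2-(diethoxyphosphoryl)-1-hydroxypropylidene]-2,2-dimethyl-1,3-dioxane-4,6-dione | CCOP(=O)(OCC)C(C)C(O)=C1C(=O)OC(C)(C)OC1=O
F3 | step 17 | allyl 4-(diethoxyphosphoryl)-3-oxopentanoate | C=CCOC(=O)CC(=O)C(C)P(=O)(OCC)OCC
F4 | step 17 | C1-alkylated allyl β-keto ester (1S; C14–CO2allyl, C12 phosphonate) | C=C(C(=O)OC)[C@H](C(C(=O)OCC=C)C(=O)C(C)P(=O)(OCC)OCC)CC[C@](C)(O[Si](CC)(CC)CC)[C@H]1CC[C@](C)(O1)[C@H](OC(C)=O)CC=C
F5 | step 17 | β-ketophosphonate (1S; C13 ketone, C12 diethyl phosphonate, terminal alkene) | C=C(C(=O)OC)[C@H](CC(=O)C(C)P(=O)(OCC)OCC)CC[C@](C)(O[Si](CC)(CC)CC)[C@H]1CC[C@](C)(O1)[C@H](OC(C)=O)CC=C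
F6 | step 17 | C11 aldehyde of the β-ketophosphonate | C=C(C(=O)OC)[C@H](CC(=O)C(C)P(=O)(OCC)OCC)CC[C@](C)(O[Si](CC)(CC)CC)[C@H]1CC[C@](C)(O1)[C@H](OC(C)=O)CC=O
F7 | step 18 | 13R epimer of 31 | C=C(C(=O)OC)[C@H]1CC[C@](C)(O[Si](CC)(CC)CC)[C@H]2CC[C@](C)(O2)[C@H](OC(C)=O)C/C=C(\C)[C@H](O)C1
F8 | step 18 | 13S chloroacetate of 31 | C=C(C(=O)OC)[C@H]1CC[C@](C)(O[Si](CC)(CC)CC)[C@H]2CC[C@](C)(O2)[C@H](OC(C)=O)C/C=C(\C)[C@@H](OC(=O)CCl)C1
F0 | step 10 | none | none
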